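**Retrosynthetic overview**

- The strategy rests on ring D, the meta-phenylene whose only substituents are the ether oxygen on C1 and the CH2CH2 link on C3. A 5-substituted cyclohexane-1,3-dione carries exactly this 1,3-pattern, so ring D is kept as a 3-chlorocyclohex-2-enone until the macrocycle is closed.
- Key disconnection: the O–C bond between the ring C oxygen and ring D (19-membered ring). It is formed by attack of the ring C phenoxide on the tethered chloroenone; ring D is then aromatized (dehydrogenation to the phenol, triflate, reduction) and the four methyl ethers are cleaved.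
- The chloroenone ring comes from Michael–Claisen annulation of an (E)-6-arylhex-3-en-2-one with diethyl malonate; the enone comes from a cinnamate by reduction and Wittig chain extension.
- Ring A–O–ring B comes from SNAr on 4-fluorobenzaldehyde; ring B–CH2CH2–ring C from a Wittig reaction and a hydrogenation that also frees the ring C phenol.
- Ring order: rings A, B and C are bought as arenes; the carbocycle of ring D is formed in step 10, the macrocycle in step 14, and ring D becomes aromatic in step 15.

Key step: step 14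

Remark on the chemistry: C5 of the cyclohexenone ring (and the centres of 14–16, 18 and F1, F2, F5) is carried as the racemate, because it is erased on aromatization; the SMILES leave it undefined. The stilbene bond of 9 is taken as an E/Z mixture. Abbreviations: ArOH = 3-{4-[2-(3-hydroxy-4,5-dimethoxyphenyl)ethyl]phenoxy}-4,5-dimethoxyphenyl (rings A, B and C; the OH is on ring C); ArOTBS = the same group with that OH as its tert-butyldimethylsilyl ether.

**Route**

Step 1
Reactants: 1 3-hydroxy-4,5-dimethoxybenzaldehyde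
Product: 2 3-(benzyloxy)-4,5-dimethoxybenzaldehyde
Conditions: BnBr, K2CO3, DMF, 60 °C
Reagents that add atoms: benzyl bromide, BrCc1ccccc1
Why: Williamson ether synthesis on the only phenol; the benzyl group is later removed without an extra step by the hydrogenation of step 7.

Step 2
Reactants: 2 3-(benzyloxy)-4,5-dimethoxybenzaldehyde
Product: 3 [3-(benzyloxy)-4,5-dimethoxyphenyl]methanol
Conditions: NaBH4, MeOH, 0 °C
Reagents that add atoms: none
Why: Borohydride reduction of an aromatic aldehyde to the benzylic alcohol, to which the ethers are inert.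

Step 3
Reactants: 3 [3-(benzyloxy)-4,5-dimethoxyphenyl]methanol
Product: 4 {[3-(benzyloxy)-4,5-dimethoxyphenyl]methyl}triphenylphosphonium bromide
Conditions: PPh3·HBr, MeCN, reflux
Reagents that add atoms: triphenylphosphine hydrobromide, [Br-].c1ccc(cc1)[PH+](c1ccccc1)c1ccccc1
Why: Direct phosphonium salt formation from an electron-rich benzylic alcohol, which ionizes readily under the mild acid and is captured by triphenylphosphine.

Step 4
Reactants: 1 3-hydroxy-4,5-dimethoxybenzaldehyde
Product: 5 ethyl (2E)-3-(3-hydroxy-4,5-dimethoxyphenyl)prop-2-enoate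
Conditions: Ph3P=CHCO2Et, toluene, 90 °C
Reagents that add atoms: ethyl (triphenylphosphoranylidene)acetate, CCOC(=O)C=P(c1ccccc1)(c1ccccc1)c1ccccc1
Why: Wittig olefination with a stabilized ylide, E-selective and too weakly basic to be quenched by the free phenol, which is kept for the next step.

Step 5
Reactants: 5 ethyl (2E)-3-(3-hydroxy-4,5-dimethoxyphenyl)prop-2-enoate; 6 4-fluorobenzaldehyde
Product: 7 ethyl (2E)-3-[3-(4-formylphenoxy)-4,5-dimethoxyphenyl]prop-2-enoate
Conditions: K2CO3, DMF, 110 °C
Reagents that add atoms: none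
Why: Nucleophilic aromatic substitution (addition–elimination through a Meisenheimer adduct) of the phenoxide on the fluoride activated by the para formyl group; this forms the ring A–O–ring B ether and leaves one aldehyde for the next coupling.

Step 6
Reactants: 4 {[3-(benzyloxy)-4,5-dimethoxyphenyl]methyl}triphenylphosphonium bromide; 7 ethyl (2E)-3-[3-(4-formylphenoxy)-4,5-dimethoxyphenyl]prop-2-enoate
Product: 9 ethyl (2E)-3-[3-(4-{2-[3-(benzyloxy)-4,5-dimethoxyphenyl]ethenyl}phenoxy)-4,5-dimethoxyphenyl]prop-2-enoate (stilbene bond E/Z), via phosphorus ylide 8 (not isolated)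
Conditions: 4, LiN(SiMe3)2, THF, −78 → 0 °C; then 7, 0 °C → rt
Reagents that add atoms: none
Why: Wittig olefination of the aromatic aldehyde with a semi-stabilized benzylic ylide preformed with a non-nucleophilic base, so the ethyl ester is untouched; the alkene geometry is irrelevant because the bond is saturated in step 7.

Step 7
Reactants: 9 ethyl (2E)-3-[3-(4-{2-[3-(benzyloxy)-4,5-dimethoxyphenyl]ethenyl}phenoxy)-4,5-dimethoxyphenyl]prop-2-enoate
Product: 10 ethyl 3-(ArOH)propanoate
Conditions: H2 (1 atm), 10% Pd/C, EtOAc/EtOH, rt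
Reagents that add atoms: none
Why: Heterogeneous catalytic hydrogenation should saturate the stilbene and cinnamate double bonds and hydrogenolyse the benzyl ether in one operation, while methyl ethers, the diaryl ether and the ester are inert.

Step 8
Reactants: 10 ethyl 3-(ArOH)propanoate
Product: 11 3-(ArOH)propanal
Conditions: i-Bu2AlH (2.2 equiv), CH2Cl2, −78 °C; MeOH, then aq. potassium sodium tartrate (KNaC4H4O6)
Reagents that add atoms: none
Why: Partial reduction of an ester by the aluminium hydride at −78 °C, where the tetrahedral aluminium hemiacetal persists until work-up; the first equivalent is consumed by the phenol, which returns on hydrolysis.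

Step 9
Reactants: 11 3-(ArOH)propanal
Product: 12 (3E)-6-(ArOH)hex-3-en-2-one
Conditions: Ph3P=CHC(O)CH3, THF, 65 °C
Reagents that add atoms: 1-(triphenylphosphoranylidene)propan-2-one, CC(=O)C=P(c1ccccc1)(c1ccccc1)c1ccccc1
Why: Wittig olefination with the stabilized acetonylidene ylide should give the E-enone and tolerates the free phenol.

Step 10
Reactants: 12 (3E)-6-(ArOH)hex-3-en-2-one; 13 diethyl malonate
Product: 17 5-[2-(ArOH)ethyl]cyclohexane-1,3-dione, via Michael adduct 14 (not isolated), via cyclic keto ester 15 (not isolated), via keto acid 16 (not isolated)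
Conditions: NaOEt (2.5 equiv), EtOH, reflux; then aq. NaOH, reflux; then HCl to pH 1, reflux
Reagents that add atoms: none
Why: Michael addition of sodiomalonate to the enone, intramolecular Claisen condensation of the methyl ketone enolate onto an ester, then saponification and decarboxylation (the classical dimedone-type annulation); the ring C phenoxide is a spectator and the new centre becomes C5 of an achiral dione.

Step 11
Reactants: 17 5-[2-(ArOH)ethyl]cyclohexane-1,3-dione
Product: 19 5-[2-(ArOTBS)ethyl]cyclohexane-1,3-dione, via bis-silyl ether 18 (not isolated)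
Conditions: TBSCl (2.5 equiv), imidazole, DMF, rt; then aq. citric acid/THF
Reagents that add atoms: tert-butyldimethylsilyl chloride, CC(C)(C)[Si](C)(C)Cl
Why: Imidazole-promoted silylation covers the phenol and the dione enol, and the acidic aqueous work-up hydrolyses only the labile vinylogous silyl ester, so the phenol alone stays masked for the chlorination.

Step 12
Reactants: 19 5-[2-(ArOTBS)ethyl]cyclohexane-1,3-dione
Product: 20 3-chloro-5-[2-(ArOTBS)ethyl]cyclohex-2-en-1-one (racemic)
Conditions: (COCl)2, DMF (cat.), CH2Cl2, 0 °C → rt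
Reagents that add atoms: oxalyl chloride, O=C(Cl)C(=O)Cl
Why: Vilsmeier-type deoxychlorination of the dione enol to the vinylogous acid chloride; the dione is symmetric, so a single racemic chloroenone should form, and the aryl silyl ether keeps the phenol from being acylated.

Step 13
Reactants: 20 3-chloro-5-[2-(ArOTBS)ethyl]cyclohex-2-en-1-one
Product: 21 3-chloro-5-[2-(ArOH)ethyl]cyclohex-2-en-1-one (racemic)
Conditions: Bu4NF, AcOH, THF, 0 °C
Reagents that add atoms: none
Why: Fluoride cleavage of the aryl silyl ether; the acetic acid buffer protonates the phenoxide as it forms, so it cannot attack a chloroenone intermolecularly at preparative concentration.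

Step 14
Reactants: 21 3-chloro-5-[2-(ArOH)ethyl]cyclohex-2-en-1-one
Product: 22 macrocyclic enone (racemic): cyclohex-2-en-1-one whose C3 is bonded to the ring C oxygen and whose C5 carries the CH2CH2 link to ring A; 19-membered ring
Conditions: Cs2CO3 (3 equiv), DMF, 60 °C, syringe-pump addition of 21 over 12 h to 1 mM final concentration
Reagents that add atoms: none
Why: The caesium phenoxide of ring C adds through oxygen to C3 of the enone, the chlorine-bearing β-carbon, to give a stabilized enolate, which expels chloride and restores the enone (vinylogous acyl substitution by addition–elimination). The closest known reaction is the carbonate-mediated etherification of phenols with 3-chlorocyclohex-2-enone to 3-aryloxycyclohexenones. The 19-membered ring closes in a 19-exo-trig sense: the attacked sp2 carbon lies in the new ring, while C2 and the carbonyl that take up the charge lie outside it. No stereocentre is formed; the racemic C5 centre is untouched and is erased in step 15. The step needs oxygen rather than carbon attack of the phenoxide, conjugate addition–elimination rather than 1,2-addition or γ-deprotonation, and cyclization rather than oligomerization. These are secured by the vinylogous acid chloride (soft β-carbon, good leaving group, reversible carbonyl addition), by a weak carbonate base in a dipolar aprotic solvent with a single free phenol in the molecule, and by slow addition at high dilution, helped by the sp3 carbons C4–C6 of the not yet aromatic ring and the two CH2CH2 tethers.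

Step 15
Reactants: 22 macrocyclic enone
Product: 24 macrocyclic phenol (ring D now 3-aryloxy-5-alkylphenol), via cross-conjugated dienone 23 (not isolated)
Conditions: Pd(O2CCF3)2 (5 mol%), 2-(dimethylamino)pyridine (10 mol%), TsOH·H2O (20 mol%), O2 (1 atm), DMSO, 80 °C
Reagents that add atoms: none
Why: Aerobic palladium-catalysed dehydrogenation of a cyclohexenone: a divalent palladium enolate at C6 undergoes β-hydride elimination towards C5 to give the 2,5-dienone, which tautomerizes to the phenol, and oxygen reoxidizes zerovalent palladium.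

Step 16
Reactants: 24 macrocyclic phenol
Product: 25 macrocyclic aryl triflate (trifluoromethanesulfonate of the ring D phenol)
Conditions: Tf2O, pyridine, CH2Cl2, 0 °C
Reagents that add atoms: trifluoromethanesulfonic anhydride, O=S(=O)(OS(=O)(=O)C(F)(F)F)C(F)(F)F
Why: O-sulfonylation of the only free phenol turns the unwanted oxygen into a leaving group for reductive removal.

Step 17
Reactants: 25 macrocyclic aryl triflate
Product: 26 macrocyclic tetramethyl ether (target with its four OH groups as OMe)
Conditions: Pd(OAc)2 (5 mol%), PPh3 (10 mol%), Et3N, HCO2H, DMF, 60 °C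
Reagents that add atoms: none
Why: Palladium-catalysed formate reduction of an aryl triflate (oxidative addition to zerovalent palladium, formate exchange, loss of CO2, reductive elimination of the C–H bond) leaves ring D as the unsubstituted meta-phenylene.

Step 18
Reactants: 26 macrocyclic tetramethyl ether
Product: 27 target CNP0511668.0
Conditions: BBr3 (10 equiv), CH2Cl2, −78 °C → rt; then degassed H2O, 0 °C, under argon
Reagents that add atoms: none
Why: Boron tribromide cleaves the four aryl methyl ethers (Lewis acid–base adduct, then bromide attack at methyl) but not the two diaryl ethers; hydrolysis of the aryl borates should give the two catechols.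

**Compound list**

1 | 3-hydroxy-4,5-dimethoxybenzaldehyde | COc1cc(C=O)cc(O)c1OC | starting material
2 | 3-(benzyloxy)-4,5-dimethoxybenzaldehyde | COc1cc(C=O)cc(OCc2ccccc2)c1OC | intermediate
3 | [3-(benzyloxy)-4,5-dimethoxyphenyl]methanol | COc1cc(CO)cc(OCc2ccccc2)c1OC | intermediate
4 | {[3-(benzyloxy)-4,5-dimethoxyphenyl]methyl}triphenylphosphonium bromide | COc1cc(C[P+](c2ccccc2)(c2ccccc2)c2ccccc2)cc(OCc2ccccc2)c1OC.[Br-] | intermediate
5 | ethyl (2E)-3-(3-hydroxy-4,5-dimethoxyphenyl)prop-2-enoate | CCOC(=O)/C=C/c1cc(O)c(OC)c(OC)c1 | intermediate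
6 | 4-fluorobenzaldehyde | O=Cc1ccc(F)cc1 | starting material
7 | ethyl (2E)-3-[3-(4-formylphenoxy)-4,5-dimethoxyphenyl]prop-2-enoate | CCOC(=O)/C=C/c1cc(OC)c(OC)c(Oc2ccc(C=O)cc2)c1 | intermediate
8 | {[3-(benzyloxy)-4,5-dimethoxyphenyl]methylidene}triphenylphosphorane (not isolated) | COc1cc(C=P(c2ccccc2)(c2ccccc2)c2ccccc2)cc(OCc2ccccc2)c1OC | intermediate
9 | ethyl (2E)-3-[3-(4-{2-[3-(benzyloxy)-4,5-dimethoxyphenyl]ethenyl}phenoxy)-4,5-dimethoxyphenyl]prop-2-enoate (stilbene bond E/Z) | CCOC(=O)/C=C/c1cc(OC)c(OC)c(Oc2ccc(C=Cc3cc(OC)c(OC)c(OCc4ccccc4)c3)cc2)c1 | intermediate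
10 | ethyl 3-(ArOH)propanoate | CCOC(=O)CCc1cc(OC)c(OC)c(Oc2ccc(CCc3cc(OC)c(OC)c(O)c3)cc2)c1 | intermediate
11 | 3-(ArOH)propanal | O=CCCc1cc(OC)c(OC)c(Oc2ccc(CCc3cc(OC)c(OC)c(O)c3)cc2)c1 | intermediate
12 | (3E)-6-(ArOH)hex-3-en-2-one | CC(=O)/C=C/CCc1cc(OC)c(OC)c(Oc2ccc(CCc3cc(OC)c(OC)c(O)c3)cc2)c1 | intermediate
13 | diethyl malonate | CCOC(=O)CC(=O)OCC | starting material
14 | diethyl 2-[1-(ArOH)-5-oxohexan-3-yl]propanedioate (racemic, not isolated) | CCOC(=O)C(C(=O)OCC)C(CC(C)=O)CCc1cc(OC)c(OC)c(Oc2ccc(CCc3cc(OC)c(OC)c(O)c3)cc2)c1 | intermediate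
15 | ethyl 6-[2-(ArOH)ethyl]-2,4-dioxocyclohexane-1-carboxylate (racemic diastereomer mixture, not isolated) | CCOC(=O)C1C(CCc2cc(OC)c(OC)c(Oc3ccc(CCc4cc(OC)c(OC)c(O)c4)cc3)c2)CC(=O)CC1=O | intermediate
16 | 6-[2-(ArOH)ethyl]-2,4-dioxocyclohexane-1-carboxylic acid (racemic diastereomer mixture, not isolated) | OC(=O)C1C(CCc2cc(OC)c(OC)c(Oc3ccc(CCc4cc(OC)c(OC)c(O)c4)cc3)c2)CC(=O)CC1=O | intermediate
17 | 5-[2-(ArOH)ethyl]cyclohexane-1,3-dione | O=C1CC(=O)CC(CCc2cc(OC)c(OC)c(Oc3ccc(CCc4cc(OC)c(OC)c(O)c4)cc3)c2)C1 | intermediate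
18 | 3-{[tert-butyl(dimethyl)silyl]oxy}-5-[2-(ArOTBS)ethyl]cyclohex-2-en-1-one (racemic, not isolated) | CC(C)(C)[Si](C)(C)OC1=CC(=O)CC(CCc2cc(OC)c(OC)c(Oc3ccc(CCc4cc(OC)c(OC)c(O[Si](C)(C)C(C)(C)C)c4)cc3)c2)C1 | intermediate
19 | 5-[2-(ArOTBS)ethyl]cyclohexane-1,3-dione | O=C1CC(=O)CC(CCc2cc(OC)c(OC)c(Oc3ccc(CCc4cc(OC)c(OC)c(O[Si](C)(C)C(C)(C)C)c4)cc3)c2)C1 | intermediate
20 | 3-chloro-5-[2-(ArOTBS)ethyl]cyclohex-2-en-1-one (racemic) | O=C1C=C(Cl)CC(CCc2cc(OC)c(OC)c(Oc3ccc(CCc4cc(OC)c(OC)c(O[Si](C)(C)C(C)(C)C)c4)cc3)c2)C1 | intermediate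
21 | 3-chloro-5-[2-(ArOH)ethyl]cyclohex-2-en-1-one (racemic; key-step precursor) | O=C1C=C(Cl)CC(CCc2cc(OC)c(OC)c(Oc3ccc(CCc4cc(O)c(OC)c(OC)c4)cc3)c2)C1 | intermediate
22 | macrocyclic 3-aryloxycyclohex-2-en-1-one (racemic; key-step product) | O=C1C=C2CC(C1)CCc1cc(OC)c(OC)c(c1)Oc1ccc(cc1)CCc1cc(O2)c(OC)c(OC)c1 | intermediate
23 | macrocyclic 3-aryloxy-5-alkylcyclohexa-2,5-dien-1-one (not isolated) | O=C1C=C2CC(=C1)CCc1cc(OC)c(OC)c(c1)Oc1ccc(cc1)CCc1cc(O2)c(OC)c(OC)c1 | intermediate
24 | macrocyclic phenol (ring D as 3-aryloxy-5-alkylphenol) | Oc1cc2cc(c1)CCc1cc(OC)c(OC)c(c1)Oc1ccc(cc1)CCc1cc(O2)c(OC)c(OC)c1 | intermediate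
25 | macrocyclic aryl trifluoromethanesulfonate | O=S(=O)(Oc1cc2cc(c1)CCc1cc(OC)c(OC)c(c1)Oc1ccc(cc1)CCc1cc(O2)c(OC)c(OC)c1)C(F)(F)F | intermediate
26 | macrocyclic tetramethyl ether of the target | COc1cc2cc(c1OC)Oc1ccc(cc1)CCc1cc(OC)c(OC)c(c1)Oc1cccc(c1)CC2 | intermediate
27 | CNP0511668.0 | Oc1cc2cc(c1O)Oc1ccc(cc1)CCc1cc(O)c(O)c(c1)Oc1cccc(c1)CC2 | target

**Step count**

Total: 18 steps. Longest linear sequence: 16 steps (steps 1–3, then 6–18).

**Steps most likely to fail**

Step 14 (ring closure). Intermolecular addition–elimination may outrun cyclization, so that linear and cyclic oligomers grow instead of the 19-membered ring. The fallback makes ring D aromatic first and closes the same O–C bond by palladium-catalysed aryl ether coupling. It sets out from 20. Luche reduction (NaBH4, CeCl3·7H2O, MeOH/THF, −20 °C) should give 3-chloro-5-[2-(ArOTBS)ethyl]cyclohex-2-en-1-ol F1. Dehydration with the Burgess reagent (benzene, 50 °C) should give 1-chloro-5-[2-(ArOTBS)ethyl]cyclohexa-1,3-diene F2, and DDQ (benzene, rt) should dehydrogenate it to 1-chloro-3-[2-(ArOTBS)ethyl]benzene F3. Bu4NF (THF, 0 °C) should free the phenol 1-chloro-3-[2-(ArOH)ethyl]benzene F4. Intramolecular C–O coupling (Pd(OAc)2, 2-(di-tert-butylphosphino)-2',4',6'-triisopropylbiphenyl, K3PO4, toluene, 100 °C, 2 mM) should then close the ring and come back to the route at 26, so that steps 15–17 are not needed.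

Step 15 (dehydrogenation). The acid and the water formed may hydrolyse the vinylogous aryl ester and reopen the macrocycle, or palladium enolate formation at C6 of the electron-rich enone may stall. The fallback replaces catalytic C–H dehydrogenation by a preformed enol ether. It sets out from 22: kinetic deprotonation at C6 and silylation (LiN(i-Pr)2, THF, −78 °C; Me3SiCl) should give the macrocyclic 3-aryloxy-1-(trimethylsilyloxy)cyclohexa-1,3-diene F5. Saegusa–Ito oxidation (Pd(OAc)2, 1.1 equiv, MeCN, rt) should give dienone 23, which tautomerizes, and the route is rejoined at 24.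

Step 8 (partial reduction). The aluminium hemiacetal may collapse before work-up, so that reduction runs on to the primary alcohol. The fallback reduces fully and reoxidizes. It sets out from 10: LiAlH4 (THF, 0 °C) should give 3-(ArOH)propan-1-ol F6, and Parikh–Doering oxidation (SO3·pyridine, DMSO, Et3N, 0 °C), which spares the phenol, should come back to the route at 11.

**Further compounds**

F1 | step 14 | 3-chloro-5-[2-(ArOTBS)ethyl]cyclohex-2-en-1-ol (racemic diastereomer mixture) | OC1C=C(Cl)CC(CCc2cc(OC)c(OC)c(Oc3ccc(CCc4cc(OC)c(OC)c(O[Si](C)(C)C(C)(C)C)c4)cc3)c2)C1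
F2 | step 14 | 1-chloro-5-[2-(ArOTBS)ethyl]cyclohexa-1,3-diene (racemic) | ClC1=CC=CC(CCc2cc(OC)c(OC)c(Oc3ccc(CCc4cc(OC)c(OC)c(O[Si](C)(C)C(C)(C)C)c4)cc3)c2)C1
F3 | step 14 | 1-chloro-3-[2-(ArOTBS)ethyl]benzene | Clc1cccc(CCc2cc(OC)c(OC)c(Oc3ccc(CCc4cc(OC)c(OC)c(O[Si](C)(C)C(C)(C)C)c4)cc3)c2)c1
F4 | step 14 | 1-chloro-3-[2-(ArOH)ethyl]benzene | Clc1cccc(CCc2cc(OC)c(OC)c(Oc3ccc(CCc4cc(OC)c(OC)c(O)c4)cc3)c2)c1
F5 | step 15 | macrocyclic 3-aryloxy-1-(trimethylsilyloxy)cyclohexa-1,3-diene (racemic) | C[Si](C)(C)OC1=CC(CCc2cc(OC)c(OC)c(c2)Oc2ccc(cc2)CCc2cc(O3)c(OC)c(OC)c2)CC3=C1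
F6 | step 8 | 3-(ArOH)propan-1-ol | OCCCc1cc(OC)c(OC)c(Oc2ccc(CCc3cc(OC)c(OC)c(O)c3)cc2)c1
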